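The plan rests on the vicinal oxygens at C5 (ether bridge) and C6 (lactone) of the in,out 11-oxabicyclo[4.4.1]undecenone core. Moving the bridge oxygen back from C5 to C6 converts the two strained seven-membered rings (oxepane O–C5–C6–C7–C8–C9–C10 and oxepinone O–C5–C4–C3–C2–C1–C10) into a cis-2,6-bridged tetrahydropyran and an eight-membered enone ring. This out,out [5.3.1] ether can be reached by ordinary ring closure. In the forward direction the ring oxygen expels a C5 sulfonate and acetate opens the epoxonium ion at C6. One operation therefore makes two C–O bonds, both seven-membered rings and the C5/C6 configurations. The precursor is a C5 chloromethanesulfonate that already carries the C7 acrylate, C8 angelate and C15 silyl ether.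

Key step: step 23

Locants and assumption:
- C1 is the ketone carbon, C2=C3 the enone alkene, C4 the CH bearing C15H2O.
- C5 and C6 are the two oxygenated carbons, C7 bears C11(=C13H2)C12O2, C8 bears the angelate, C9 is CH2, and C10 is the quaternary carbon bearing C14H3.
- TBS = tert-butyldimethylsilyl; TBDPS = tert-butyldiphenylsilyl.
- The target is (4R,5R,6S,7R,8R,10S) and precursor 31 is (4R,5S,6R,7R,8R,10S), so only C5 and C6 differ, each by one inversion.
- The C1 carbinol centre of 21 and 22 is assumed to be an epimer mixture. It is erased in step 16.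

Step 1
Reactants: 1 dimethyl (R)-malate
Product: 2 methyl (R)-3,4-dihydroxybutanoate
Conditions: BH3·SMe2, NaBH4 (5 mol %), THF, 0 °C to rt; MeOH quench
Reagents that add atoms: none
Why: Hydroxyl-directed chemoselective borane reduction, in which the alkoxyborane formed at the future C6 oxygen delivers hydride only to the neighbouring C5 ester, the remote C8 ester survives and the stereocentre is untouched.

Step 2
Reactants: 2 methyl (R)-3,4-dihydroxybutanoate
Product: 3 methyl (R)-4-(TBDPS-oxy)-3-hydroxybutanoate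
Conditions: TBDPSCl, imidazole, CH2Cl2, 0 °C
Reagents that add atoms: tert-butyldiphenylsilyl chloride, Cl[Si](c1ccccc1)(c1ccccc1)C(C)(C)C
Why: Selective silylation, in which the bulky chlorosilane should react only at the primary C5 hydroxyl and leave the C6 hydroxyl free as the later ring oxygen.

Step 3
Reactants: 3 methyl (R)-4-(TBDPS-oxy)-3-hydroxybutanoate
Product: 4 methyl (2S,3R)-2-allyl-4-(TBDPS-oxy)-3-hydroxybutanoate (C7 S, C6 R)
Conditions: LiN(i-Pr)2 (2.2 equiv), THF, −78 to −20 °C; allyl bromide, DMPU, −78 to −20 °C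
Reagents that add atoms: allyl bromide, C=CCBr
Why: Fráter–Seebach alkylation, in which the lithium-chelated dianion should be allylated on the face opposite the C5 chain and so set C7 anti to the C6 hydroxyl.

Step 4
Reactants: 4 methyl (2S,3R)-2-allyl-4-(TBDPS-oxy)-3-hydroxybutanoate; 5 tert-butyldimethyl(prop-2-yn-1-yloxy)silane
Product: 7 (5S,6R)-5-allyl-1-(TBS-oxy)-7-(TBDPS-oxy)-6-hydroxyhept-2-yn-4-one, via Weinreb amide 6 (not isolated)
Conditions: MeNH(OMe)·HCl, i-PrMgCl, THF, −20 °C; then lithium acetylide from 5 and n-BuLi, THF, −78 to 0 °C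
Reagents that add atoms: N,O-dimethylhydroxylamine hydrochloride (atoms found in 6 only), CNOC.Cl
Why: One-pot Weinreb ketone synthesis, in which the magnesium amide turns the ester into 6, the chelated adduct of 6 and the acetylide stops at the ketone stage, and the C6 alkoxide disfavours enolisation at C7.

Step 5
Reactants: 7 (5S,6R)-β-hydroxy ynone
Product: 8 (2R,3S)-3-allyl-2-(TBDPS-oxymethyl)-6-(TBS-oxymethyl)-2,3-dihydro-4H-pyran-4-one (C6 R, C7 S)
Conditions: AgOSO2CF3 (10 mol %), CH2Cl2, rt, dark
Reagents that add atoms: none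
Why: Silver-catalysed 6-endo-dig oxa-Michael cycloisomerisation of a β-hydroxy ynone, in which the C6 hydroxyl adds to the activated alkyne carbon C10, C6 and C7 are not touched, and their trans arrangement is also the thermodynamic one.

Step 6
Reactants: 8 dihydropyranone
Product: 10 tetrahydropyran-4-one (6R,7S,10S) bearing C6-CH2OTBDPS cis to C10-CH2OTBS plus C7-allyl plus axial C10-CH3, via silyl enol ether 9 (not isolated)
Conditions: CuI, MeLi (gives Me2CuLi), Me3SiCl, Et2O–THF, −78 °C; then 1 M citric acid, THF, 0 °C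
Reagents that add atoms: lithium dimethylcuprate Me2CuLi, [Li+].C[Cu-]C; chlorotrimethylsilane (atoms found in 9 only), C[Si](C)(C)Cl
Why: Chlorosilane-accelerated conjugate addition of a Gilman cuprate to a 2,3-dihydro-4H-pyran-4-one, in which axial attack on the half-chair with the C6 and C7 groups pseudo-equatorial should place the methyl group trans to the C6 arm (C10 S, both CH2O arms cis), while trapping as 9 blocks retro-oxa-Michael opening.

Step 7
Reactants: 10 tetrahydropyran-4-one
Product: 11 axial C8 alcohol (6R,7R,8R,10S)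
Conditions: LiBH(s-Bu)3, THF, −78 °C; then H2O2, aq NaOH, 0 °C
Reagents that add atoms: none
Why: Diastereoselective ketone reduction with a bulky trialkylborohydride, in which the axial C10 methyl group closes the axial trajectory so that hydride should enter equatorially and give the axial 8R alcohol cis to the C7 side chain.

Step 8
Reactants: 11 axial C8 alcohol; 12 angelic acid
Product: 14 C8 angelate (6R,7R,8R,10S), via mixed anhydride 13 (not isolated)
Conditions: 2,4,6-trichlorobenzoyl chloride, Et3N, toluene, rt; then 11, 80 °C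
Reagents that add atoms: 2,4,6-trichlorobenzoyl chloride (atoms found in 13 only), O=C(Cl)c1c(Cl)cc(Cl)cc1Cl
Why: Yamaguchi-type esterification without nucleophilic catalyst, in which 13 acylates the hindered alcohol at the angeloyl carbonyl with retention at C8 and the absence of DMAP avoids the addition–elimination that would turn angelate into tiglate.

Step 9
Reactants: 14 C8 angelate
Product: 15 C12 aldehyde (C7-CH2CHO)
Conditions: OsO4 (2 mol %), NaIO4, 2,6-lutidine, dioxane–H2O, rt
Reagents that add atoms: sodium periodate NaIO4, [Na+].[O-]I(=O)(=O)=O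
Why: Lemieux–Johnson oxidation, in which OsO4 should dihydroxylate the electron-rich monosubstituted allyl double bond far faster than the electron-poor trisubstituted angelate and NaIO4 cleaves the diol.

Step 10
Reactants: 15 C12 aldehyde
Product: 16 2-substituted acrolein (C7-C(=CH2)CHO)
Conditions: CH2=NMe2 iodide (Eschenmoser's salt), Et3N, CH2Cl2, rt
Reagents that add atoms: N,N-dimethylmethyleneiminium iodide, C=[N+](C)C.[I-]
Why: Mannich α-methylenation of an aldehyde, in which the enol adds to the iminium ion at C11 and triethylamine eliminates dimethylamine, installing C13 under conditions that leave the angelate alone.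

Step 11
Reactants: 16 2-substituted acrolein
Product: 18 methyl acrylate ester (C7-C(=CH2)CO2Me), via acrylic acid 17 (not isolated)
Conditions: NaClO2, NaH2PO4, 2-methyl-2-butene, t-BuOH–H2O, 0 °C; crude acid, MeI, KHCO3, DMF, rt
Reagents that add atoms: sodium chlorite NaClO2, [Na+].[O-]Cl=O; methyl iodide, CI
Why: Pinnick oxidation followed by carboxylate O-alkylation, in which chlorous acid oxidises the enal without touching the alkenes and bicarbonate methylation avoids diazoalkane cycloaddition to the acrylate.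

Step 12
Reactants: 18 methyl acrylate ester
Product: 19 C1 primary alcohol
Conditions: camphorsulfonic acid (10 mol %), MeOH–CH2Cl2, 0 °C to rt
Reagents that add atoms: none
Why: Acid-catalysed silyl ether solvolysis, in which a primary TBS ether is cleaved far faster than a TBDPS ether so that only the C1 hydroxyl should be released.

Step 13
Reactants: 19 C1 primary alcohol
Product: 20 C1 aldehyde
Conditions: Dess–Martin periodinane, NaHCO3, CH2Cl2, 0 °C to rt
Reagents that add atoms: none
Why: Dess–Martin oxidation, a neutral method that stops at the aldehyde, which cannot epimerise because C10 is quaternary.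

Step 14
Reactants: 20 C1 aldehyde
Product: 21 C1 vinyl carbinol (C1 epimers)
Conditions: CH2=CHMgBr, THF, −78 °C; aq NH4Cl
Reagents that add atoms: vinylmagnesium bromide CH2=CHMgBr, C=C[Mg]Br
Why: Grignard 1,2-addition, in which the α-alkoxy aldehyde should react at −78 °C much faster than either ester and the uncontrolled C1 centre is erased in step 16.

Step 15
Reactants: 21 C1 vinyl carbinol
Product: 22 C1,C5 diol
Conditions: HF·pyridine, pyridine, THF, 0 °C to rt; used at once
Reagents that add atoms: none
Why: Fluoride-mediated desilylation in a weakly acidic medium, which frees the primary C5 hydroxyl without alkoxide formation, so lactonisation onto C12 and addition to the acrylate are disfavoured.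

Step 16
Reactants: 22 C1,C5 diol
Product: 23 C1 vinyl ketone C5 aldehyde (6R,7R,8R,10S)
Conditions: Dess–Martin periodinane (3 equiv), NaHCO3, CH2Cl2, 0 °C
Reagents that add atoms: none
Why: Double Dess–Martin oxidation, which makes the vinyl ketone and the aldehyde in one operation, removes the C1 centre and, being non-basic, should preserve C6 next to the new aldehyde.

Step 17
Reactants: 24 propargyl alcohol
Product: 25 tert-butyldiphenyl(prop-2-yn-1-yloxy)silane
Conditions: TBDPSCl, imidazole, CH2Cl2, rt
Reagents that add atoms: tert-butyldiphenylsilyl chloride, Cl[Si](c1ccccc1)(c1ccccc1)C(C)(C)C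
Why: Standard silyl ether formation, choosing the acid-stable group that must survive the acetic acid medium of step 23.

Step 18
Reactants: 25 TBDPS propargyl ether
Product: 26 (E)-3-(TBDPS-oxy)prop-1-enylboronic acid pinacol ester
Conditions: pinacolborane, Cp2ZrHCl (5 mol %), Et3N (5 mol %), neat, 60 °C
Reagents that add atoms: pinacolborane, [H]B1OC(C)(C)C(C)(C)O1
Why: Zirconium-catalysed syn hydroboration of a terminal alkyne, which places boron at the terminus and fixes the E geometry.

Step 19
Reactants: 26 (E)-alkenylboronate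
Product: 27 (E)-4-(TBDPS-oxy)but-2-enylboronic acid pinacol ester
Conditions: BrCH2Cl, n-BuLi, THF, −78 °C to rt
Reagents that add atoms: bromochloromethane, ClCBr
Why: Matteson homologation, in which (chloromethyl)lithium forms the ate complex and 1,2-migration of the alkenyl group proceeds with retention of the E geometry.

Step 20
Reactants: 23 C1 vinyl ketone C5 aldehyde; 27 (E)-allylboronate
Product: 29 homoallylic alcohol (4R,5S,6R,7R,8R,10S) bearing C4-vinyl plus C4-CH2OTBDPS, via pinacol borate 28 (not isolated)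
Conditions: (S)-3,3′-bis(2,4,6-triisopropylphenyl)-1,1′-binaphthyl-2,2′-diyl hydrogen phosphate (10 mol %), 4 Å molecular sieves, toluene, −30 °C; pH 7 buffer
Reagents that add atoms: none
Why: Chiral phosphoric acid-catalysed allylboration through a closed chair transition state, in which the E-boronate gives the anti C4/C5 pair (4R), Si-face attack (5S, C5–O anti to C6–O) follows the Felkin–Anh/Cornforth bias of the α-alkoxy aldehyde and is reinforced by the acid enantiomer chosen as matched, and the vinyl ketone is inert to the boronate.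

Step 21
Reactants: 29 homoallylic alcohol
Product: 30 out,out 11-oxabicyclo[5.3.1]undecenone C5 alcohol (4R,5S,6R,7R,8R,10S; Z-enone)
Conditions: second-generation Hoveyda–Grubbs catalyst (10 mol %), CH2Cl2 (2 mM), 40 °C
Reagents that add atoms: none
Why: Ring-closing metathesis of the C3 vinyl group and the vinyl ketone, helped by reversible addition of the 5S hydroxyl to the C1 ketone, which holds both vinyl groups 1,3-cis on a dioxane ring so that closure resembles a six-membered one; the ring enforces the Z-alkene, and the 1,1-disubstituted acrylate and the angelate should be too unreactive to compete at 40 °C.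

Step 22
Reactants: 30 bicyclic C5 alcohol
Product: 31 out,out 11-oxabicyclo[5.3.1]undecenone C5 chloromethanesulfonate (4R,5S,6R,7R,8R,10S)
Conditions: ClCH2SO2Cl, pyridine, CH2Cl2, 0 °C; used without storage
Reagents that add atoms: chloromethanesulfonyl chloride, ClCS(=O)(=O)Cl
Why: O-Sulfonylation with retention at C5, in which the chloro analogue of a mesylate is chosen because it ionises at lower temperature, pyridine is too weak a base to remove the vinylogously acidic C4 proton, and the open hydroxy enone is drained from any transannular hemiketal.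

Step 23
Reactants: 31 C5 chloromethanesulfonate
Product: 33 in,out 11-oxabicyclo[4.4.1]undecenone C6 acetate (4R,5R,6S,7R,8R,10S), via epoxonium ion 32 (not isolated)
Conditions: Zn(OAc)2 (5 equiv), NaOAc (2 equiv), AcOH–H2O 9:1, 50 °C
Reagents that add atoms: zinc acetate Zn(OAc)2, [Zn+2].CC(=O)[O-].CC(=O)[O-]
Why: Proposed new method: in the conformer with the C5–O sulfonate bond antiperiplanar to the C6–O ring bond (C4 gauche to the ring oxygen, H5 turned inward), Zn(OAc)2-assisted ionisation is driven by the ring oxygen, which attacks C5 from the rear to give epoxonium ion 32, and acetate then attacks C6 anti to the breaking C6–O bond. The closest known reaction type is the zinc acetate-promoted ring expansion of 2-(1-sulfonyloxyalkyl)tetrahydropyrans to 3-acyloxyoxepanes, shown so far only on monocyclic and fused ethers and never on a bridged one. The C5–O bond forms by 3-exo-tet attack inside the eight-membered ring and closes the oxepinone ring O–C5–C4–C3–C2–C1–C10, while SN2 opening of the three-membered ring at C6 enlarges the tetrahydropyran to the oxepane O–C5–C6–C7–C8–C9–C10. Both new stereocentres arise by stereospecific inversion, C5 (S to R) being dictated by the configuration of the sulfonate carbon and C6 (R to S) by backside opening, so the in,out array follows from the out,out precursor without any bond being made across opposite faces. The step needs attack at C6 rather than C5 and ionisation faster than loss of the C4 proton: C5 is screened by the C4 branch with its bulky silyl ether, C6 is open along the equatorial direction of the chair, and the buffered weakly acidic medium with the labile sulfonate at 50 °C disfavours vinylogous E1cB elimination. Water capture at C6 would give 34 and then 35, so that material is not lost.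

Step 24
Reactants: 33 C6 acetate
Product: 35 C15-TBDPS ether of the target (trans 6,7-α-methylene-γ-lactone), via C6 hydroxy ester 34 (not isolated)
Conditions: HCl (0.1 M in MeOH), 0 °C to rt
Reagents that add atoms: none
Why: Acid-catalysed transesterification and lactonisation, in which the unconjugated acetate should be exchanged faster than the conjugated hindered angelate, the freed C6 hydroxyl closes the γ-lactone on the neighbouring acrylate ester with all centres retained, and the absence of base avoids alkoxide addition to the enone and the methylene lactone as well as C4 deprotonation with loss of the ether bridge.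

Step 25
Reactants: 35 C15-TBDPS ether
Product: 36 target CNP0274187.1
Conditions: HF·pyridine, pyridine, THF, 0 °C to rt
Reagents that add atoms: none
Why: Fluoride-mediated desilylation in a weakly acidic buffer, which releases the C15 hydroxyl without the basic conditions that would endanger the enone, the methylene lactone and the angelate.

Compound list
1 | dimethyl (R)-malate | COC(=O)C[C@@H](O)C(=O)OC | starting material
2 | methyl (R)-3,4-dihydroxybutanoate | COC(=O)C[C@@H](O)CO | intermediate
3 | methyl (R)-4-(TBDPS-oxy)-3-hydroxybutanoate | COC(=O)C[C@@H](O)CO[Si](c1ccccc1)(c1ccccc1)C(C)(C)C | intermediate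
4 | methyl (2S,3R)-2-allyl-4-(TBDPS-oxy)-3-hydroxybutanoate | C=CC[C@H](C(=O)OC)[C@@H](O)CO[Si](c1ccccc1)(c1ccccc1)C(C)(C)C | intermediate
5 | tert-butyldimethyl(prop-2-yn-1-yloxy)silane | C#CCO[Si](C)(C)C(C)(C)C | starting material
6 | (2S,3R)-N-methoxy-N-methyl amide of 4 (not isolated) | C=CC[C@H](C(=O)N(C)OC)[C@@H](O)CO[Si](c1ccccc1)(c1ccccc1)C(C)(C)C | intermediate
7 | (5S,6R)-5-allyl-1-(TBS-oxy)-7-(TBDPS-oxy)-6-hydroxyhept-2-yn-4-one | C=CC[C@H](C(=O)C#CCO[Si](C)(C)C(C)(C)C)[C@@H](O)CO[Si](c1ccccc1)(c1ccccc1)C(C)(C)C | intermediate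
8 | (2R,3S)-3-allyl-2-(TBDPS-oxymethyl)-6-(TBS-oxymethyl)-2,3-dihydro-4H-pyran-4-one | C=CC[C@H]1[C@H](CO[Si](c2ccccc2)(c2ccccc2)C(C)(C)C)OC(CO[Si](C)(C)C(C)(C)C)=CC1=O | intermediate
9 | C8 trimethylsilyl enol ether of 10 (C8=C9; not isolated) | C=CC[C@H]1[C@H](CO[Si](c2ccccc2)(c2ccccc2)C(C)(C)C)O[C@@](C)(C=C1O[Si](C)(C)C)CO[Si](C)(C)C(C)(C)C | intermediate
10 | tetrahydropyran-4-one (6R,7S,10S): C6-CH2OTBDPS and C10-CH2OTBS cis, C7-allyl trans to the C6 arm, C10-CH3 | C=CC[C@H]1[C@H](CO[Si](c2ccccc2)(c2ccccc2)C(C)(C)C)O[C@@](C)(CC1=O)CO[Si](C)(C)C(C)(C)C | intermediate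
11 | tetrahydropyran-4-ol (6R,7R,8R,10S), C8-OH axial and cis to C7-allyl | C=CC[C@H]1[C@H](CO[Si](c2ccccc2)(c2ccccc2)C(C)(C)C)O[C@@](C)(C[C@H]1O)CO[Si](C)(C)C(C)(C)C | intermediate
12 | angelic acid, (Z)-2-methylbut-2-enoic acid | C/C=C(/C)C(=O)O | starting material
13 | angelic 2,4,6-trichlorobenzoic anhydride (not isolated) | C/C=C(/C)C(=O)OC(=O)c1c(Cl)cc(Cl)cc1Cl | intermediate
14 | C8 angelate of 11 | C=CC[C@H]1[C@H](CO[Si](c2ccccc2)(c2ccccc2)C(C)(C)C)O[C@@](C)(C[C@H]1OC(=O)/C(C)=C\C)CO[Si](C)(C)C(C)(C)C | intermediate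
15 | C7-CH2CHO aldehyde | O=CC[C@H]1[C@H](CO[Si](c2ccccc2)(c2ccccc2)C(C)(C)C)O[C@@](C)(C[C@H]1OC(=O)/C(C)=C\C)CO[Si](C)(C)C(C)(C)C | intermediate
16 | C7-C(=CH2)CHO enal | C=C(C=O)[C@H]1[C@H](CO[Si](c2ccccc2)(c2ccccc2)C(C)(C)C)O[C@@](C)(C[C@H]1OC(=O)/C(C)=C\C)CO[Si](C)(C)C(C)(C)C | intermediate
17 | C7-C(=CH2)CO2H acid (not isolated) | C=C(C(=O)O)[C@H]1[C@H](CO[Si](c2ccccc2)(c2ccccc2)C(C)(C)C)O[C@@](C)(C[C@H]1OC(=O)/C(C)=C\C)CO[Si](C)(C)C(C)(C)C | intermediate
18 | C7-C(=CH2)CO2Me ester, C5-OTBDPS, C1-OTBS | C=C(C(=O)OC)[C@H]1[C@H](CO[Si](c2ccccc2)(c2ccccc2)C(C)(C)C)O[C@@](C)(C[C@H]1OC(=O)/C(C)=C\C)CO[Si](C)(C)C(C)(C)C | intermediate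
19 | C1 primary alcohol | C=C(C(=O)OC)[C@H]1[C@H](CO[Si](c2ccccc2)(c2ccccc2)C(C)(C)C)O[C@@](C)(C[C@H]1OC(=O)/C(C)=C\C)CO | intermediate
20 | C1 aldehyde | C=C(C(=O)OC)[C@H]1[C@H](CO[Si](c2ccccc2)(c2ccccc2)C(C)(C)C)O[C@@](C)(C[C@H]1OC(=O)/C(C)=C\C)C=O | intermediate
21 | C1 vinyl carbinol (C1 epimers) | C=C(C(=O)OC)[C@H]1[C@H](CO[Si](c2ccccc2)(c2ccccc2)C(C)(C)C)O[C@@](C)(C[C@H]1OC(=O)/C(C)=C\C)C(O)C=C | intermediate
22 | C1,C5 diol (C1 epimers) | C=C(C(=O)OC)[C@H]1[C@H](CO)O[C@@](C)(C[C@H]1OC(=O)/C(C)=C\C)C(O)C=C | intermediate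
23 | C1 vinyl ketone, C5 aldehyde (6R,7R,8R,10S) | C=C(C(=O)OC)[C@H]1[C@H](C=O)O[C@@](C)(C[C@H]1OC(=O)/C(C)=C\C)C(=O)C=C | intermediate
24 | propargyl alcohol | C#CCO | starting material
25 | tert-butyldiphenyl(prop-2-yn-1-yloxy)silane | C#CCO[Si](c1ccccc1)(c1ccccc1)C(C)(C)C | intermediate
26 | (E)-3-(TBDPS-oxy)prop-1-enylboronic acid pinacol ester | CC1(C)OB(/C=C/CO[Si](c2ccccc2)(c2ccccc2)C(C)(C)C)OC1(C)C | intermediate
27 | (E)-4-(TBDPS-oxy)but-2-enylboronic acid pinacol ester | CC1(C)OB(C/C=C/CO[Si](c2ccccc2)(c2ccccc2)C(C)(C)C)OC1(C)C | intermediate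
28 | C5-O pinacol borate of 29 (not isolated) | C=C(C(=O)OC)[C@H]1[C@H]([C@@H](OB2OC(C)(C)C(C)(C)O2)[C@@H](CO[Si](c2ccccc2)(c2ccccc2)C(C)(C)C)C=C)O[C@@](C)(C[C@H]1OC(=O)/C(C)=C\C)C(=O)C=C | intermediate
29 | monocyclic diene: C5-OH (5S), C4 (4R) with vinyl and CH2OTBDPS, C1 vinyl ketone | C=C(C(=O)OC)[C@H]1[C@H]([C@@H](O)[C@@H](CO[Si](c2ccccc2)(c2ccccc2)C(C)(C)C)C=C)O[C@@](C)(C[C@H]1OC(=O)/C(C)=C\C)C(=O)C=C | intermediate
30 | out,out 11-oxabicyclo[5.3.1]undecenone C5 alcohol | C=C(C(=O)OC)[C@H]1[C@H]2O[C@@](C)(C[C@H]1OC(=O)/C(C)=C\C)C(=O)/C=C\[C@H](CO[Si](c3ccccc3)(c3ccccc3)C(C)(C)C)[C@@H]2O | intermediate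
31 | out,out 11-oxabicyclo[5.3.1]undecenone C5 chloromethanesulfonate (key-step precursor) | C=C(C(=O)OC)[C@H]1[C@H]2O[C@@](C)(C[C@H]1OC(=O)/C(C)=C\C)C(=O)/C=C\[C@H](CO[Si](c3ccccc3)(c3ccccc3)C(C)(C)C)[C@@H]2OS(=O)(=O)CCl | intermediate
32 | epoxonium ion, oxygen bonded to C5, C6 and C10 (not isolated) | C=C(C(=O)OC)[C@H]1[C@H]2[O+]3[C@@](C)(C[C@H]1OC(=O)/C(C)=C\C)C(=O)/C=C\[C@H](CO[Si](c4ccccc4)(c4ccccc4)C(C)(C)C)[C@H]23 | intermediate
33 | in,out 11-oxabicyclo[4.4.1]undecenone C6 acetate (key-step product) | C=C(C(=O)OC)[C@H]1[C@H](OC(C)=O)[C@@H]2O[C@@](C)(C[C@H]1OC(=O)/C(C)=C\C)C(=O)C=C[C@@H]2CO[Si](c3ccccc3)(c3ccccc3)C(C)(C)C | intermediate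
34 | C6 hydroxy ester (not isolated) | C=C(C(=O)OC)[C@H]1[C@H](O)[C@@H]2O[C@@](C)(C[C@H]1OC(=O)/C(C)=C\C)C(=O)C=C[C@@H]2CO[Si](c3ccccc3)(c3ccccc3)C(C)(C)C | intermediate
35 | C15-TBDPS ether of the target | C=C1C(=O)O[C@@H]2[C@@H]3O[C@@](C)(C[C@@H](OC(=O)/C(C)=C\C)[C@@H]12)C(=O)C=C[C@@H]3CO[Si](c4ccccc4)(c4ccccc4)C(C)(C)C | intermediate
36 | CNP0274187.1 | C=C1C(=O)O[C@@H]2[C@@H]3O[C@@](C)(C[C@@H](OC(=O)/C(C)=C\C)[C@@H]12)C(=O)C=C[C@@H]3CO | target

Total step count: 25. Longest linear sequence: 22 (steps 1–16 and 20–25).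

Steps most likely to fail

1. Step 23.
The epoxonium ion may be opened at C5 instead of C6, or may never form because the antiperiplanar conformer is too sparsely populated. The sulfonate may also be lost by vinylogous elimination through the C4 proton.
The fallback sets out from 29 and returns at 33, and it moves the oxygen shift to the monocyclic stage, which is the known substrate class. Alcohol 29 is sulfonylated with ClCH2SO2Cl and pyridine to the monocyclic chloromethanesulfonate F1. Zn(OAc)2 in buffered aqueous acetic acid expands its tetrahydropyran to the 2,7-trans oxepane C6 acetate F2. Ring-closing metathesis of the vinyl ketone and the C3 vinyl group of F2 (second-generation Hoveyda–Grubbs catalyst, high dilution, toluene, 80 °C) then closes the enone bridge to 33. Closure of this type is known for carbocyclic in,out bicyclo[4.4.1]undecenes.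

2. Step 21.
Oligomerisation, or competing six-membered closure of the C3 vinyl group onto the acrylate methylene, may outrun the bridging closure.
The fallback sets out from 29 and returns at 30, and it uses a ketal tether. Camphorsulfonic acid and trimethyl orthoformate in MeOH lock the C5 oxygen onto C1 as the mixed methyl ketal F3, a 2,9-dioxabicyclo[3.3.1]nonane with both vinyl-bearing groups cis. Metathesis then has to close only a dihydropyran ring and gives the cage ketal F4. Mild aqueous acid hydrolysis of this allylic ketal releases the C1 ketone and the C5 hydroxyl of 30.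

3. Step 6.
Addition to the fully substituted β-carbon may be too slow, or the enolate may open the ring by retro-oxa-Michael reaction and scramble C10.
The fallback sets out from 4 and returns at 10, and it activates the acceptor with a removable ester.
- Cross-Claisen condensation of 4 with excess lithium enolate of allyl acetate gives the β-keto ester F5.
- C-acylation with (TBS-oxy)acetyl chloride (MgCl2, pyridine) and acid-induced cyclodehydration give the 5-allyloxycarbonyl dihydropyranone F6.
- Me2CuLi adds axially to this doubly activated alkene to give F7.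
- Pd(PPh3)4 with morpholine removes the allyl ester with decarboxylation to give 10.

Further compounds
F1 | step 23 | monocyclic C5 chloromethanesulfonate of 29 | C=C(C(=O)OC)[C@H]1[C@H]([C@@H](OS(=O)(=O)CCl)[C@@H](CO[Si](c2ccccc2)(c2ccccc2)C(C)(C)C)C=C)O[C@@](C)(C[C@H]1OC(=O)/C(C)=C\C)C(=O)C=C
F2 | step 23 | 2,7-trans oxepane C6 acetate with C5 side chain and C1 vinyl ketone | C=C(C(=O)OC)[C@H]1[C@H](OC(C)=O)[C@@H]([C@@H](CO[Si](c2ccccc2)(c2ccccc2)C(C)(C)C)C=C)O[C@@](C)(C[C@H]1OC(=O)/C(C)=C\C)C(=O)C=C
F3 | step 21 | mixed methyl ketal of 29 (C5–O–C1 tether, 2,9-dioxabicyclo[3.3.1]nonane) | C=C(C(=O)OC)[C@H]1[C@H]2O[C@@](C)(C[C@H]1OC(=O)/C(C)=C\C)[C@@](OC)(C=C)O[C@H]2[C@@H](CO[Si](c3ccccc3)(c3ccccc3)C(C)(C)C)C=C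
F4 | step 21 | cage ketal after metathesis (C2=C3 in a dihydropyran ring) | C=C(C(=O)OC)[C@H]1[C@H]2O[C@@](C)(C[C@H]1OC(=O)/C(C)=C\C)[C@@]3(OC)C=C[C@H](CO[Si](c4ccccc4)(c4ccccc4)C(C)(C)C)[C@@H]2O3
F5 | step 6 | allyl (4S,5R)-4-allyl-6-(TBDPS-oxy)-5-hydroxy-3-oxohexanoate | C=CC[C@H](C(=O)CC(=O)OCC=C)[C@@H](O)CO[Si](c1ccccc1)(c1ccccc1)C(C)(C)C
F6 | step 6 | 5-allyloxycarbonyl analogue of dihydropyranone 8 | C=CC[C@H]1[C@H](CO[Si](c2ccccc2)(c2ccccc2)C(C)(C)C)OC(CO[Si](C)(C)C(C)(C)C)=C(C(=O)OCC=C)C1=O
F7 | step 6 | C9 allyloxycarbonyl analogue of tetrahydropyranone 10 (C9 enolisable) | C=CC[C@H]1[C@H](CO[Si](c2ccccc2)(c2ccccc2)C(C)(C)C)O[C@@](C)(C(C(=O)OCC=C)C1=O)CO[Si](C)(C)C(C)(C)C
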